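## The problem

Asterelin A (24) is a macrocyclic bis(bibenzyl) in which rings A and B are joined a second time through oxygen, so that a planar dibenzofuran sits inside an 18-membered ring. The ring runs from C1 of the dibenzofuran through CH2CH2 to ring D (para), across an ether oxygen to C3 of ring C, and from C1 of ring C through CH2CH2 back to C7. There is no stereogenic centre, so every question is one of regiochemistry and ring closure. Ring A has four different neighbours (alkyl at C1, OH at C3, the furan oxygen at C4a, the aryl bond at C9b), and any route that makes the C9a–C9b or C4a–O bond late must choose between ortho positions that differ only slightly. The macrocycle must be closed either around the flat tricycle, whose C1 and C7 arms diverge, or before the tricycle is complete. The two phenols are oxidation-prone and are best released last, and β-dicarbonyl intermediates will not tolerate strong Lewis acids; the diaryl ether and the CH2CH2 bridges are robust. The enabling feature is that ring A, read as C1 (bridge), C2 (H), C3 (OH), C4 (H), C4a (O5), C9b (aryl), is a 5-alkylresorcinol, the pattern produced when a poly-β-carbonyl chain folds by an aldol between C2 and C1. Its C4a–O5 unit together with ring B is simply a benzofuran, so the C4a oxygen is already an enol ether and ring A can be grown on C2 and C3 of a benzofuran made in one step.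

## Retrosynthesis

**24 back to 21.** The ring C O–CH3 bond and the C2–carboxyl bond of ring A are cut. The methyl ether comes with commercial aldehyde 3 and, unlike a benzyl ether, survives the hydrogenation of step 8. The ester is what remains of the activating group of the fold. Acid 22 has its carboxyl ortho to OH and para to the furan oxygen, so it should lose CO2 on heating to give 23. The forward steps must hydrolyse a hindered ester and cleave one aryl methyl ether without touching aryl–O–aryl bonds.

**21 back to 19.** The C1–C2 bond of ring A is cut, passing through aldol adduct 20. The alternatives for ring A, a late C9a–C9b biaryl bond or a late C4a–O bond, each face an ortho/ortho' choice. This cut has none, because the benzofuran already holds C4a–O5 and C9a–C9b. The precursor 19 has one ring fewer, and its C1 is a freely rotating acyl carbon. The forward reaction must make the keto ester CH2 attack the acyl ketone and no other pairing.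

**19 back to 15.** The bond between the chain ketone carbon and the malonate-derived CH2 is cut (19 from acyl imidazolide 18 and acid 17), then the oxidation level is taken back through alcohol 16 to acetate 15. The two-carbon stub is carried as an acetoxyethyl group for two reasons: a β-keto ester would not survive the Lewis acid of the ring closure, and a second carboxylic acid could not be distinguished from the one to be activated. The forward steps need a primary alcohol oxidised to an arylacetic acid beside a ketone, and a C-acylation under near-neutral conditions.

**15 back to 13.** The bond between benzofuran C3 and the acyl carbon is cut (via acid chloride 14). This places the macrocyclisation at the most nucleophilic carbon of the seco compound, and the carbonyl it introduces becomes C1 of ring A, so it never needs reducing. Closing at the ether or at a bridge would use equally long sequences but would leave the acyl group to be installed separately. The forward reaction must favour an 18-membered closure at C3 over oligomerisation and over attack on rings C and D.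

**13 back to 6 and 11.** The central CH2–CH2 bond of the B–C bridge is cut: Wittig olefination to 12 and hydrogenation. The same hydrogenation removes the benzyl ester, so the acid of 13 appears without a separate deprotection. The two fragments are of similar size, and the forward steps need only a mild base that spares an acetate and a benzyl ester.

**11 back to 7 and 8.** The aryl–alkyne bond and the O–C2 bond of the furan are cut. Acetate 11 comes from alcohol 10, which comes from iodophenol 7 and alkyne 8 by Sonogashira coupling and in-situ cyclisation of alkynylphenol 9. The formyl group of 7 ends at benzofuran C6, exactly where the bridge must leave, and the alkyne supplies C2 with its two-carbon stub. No other benzofuran synthesis gives this substitution in one step from commercial materials.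

**6 back to 1 and 3.** The ring C–O bond of the diaryl ether is cut (Ullmann coupling of phenol 2 with bromide 3 to 4), and the phosphonium group of 6 is traced through alcohol 5 to the aldehyde. Ester 2 is acid 1 protected as the benzyl ester. The ether is made while ring C still carries the formyl group, which both activates the bromide and later becomes the ylide carbon.

## Roads not taken

**Alternative 1:** The cut is the ether bond between the ring D oxygen and ring C, made last on a finished dibenzofuran. The open-chain bis(halophenol) A2 carries a 3,5-dibromo-4-hydroxyphenethyl arm on C7 and a 3,5-dichloro-4-hydroxyphenethyl arm on C1. It would be oxidised with Tl(NO3)3 in methanol. The dichlorophenol oxygen attacks a bromine-bearing ortho carbon of the more easily oxidised dibromophenol ring, the 18-membered ring closes, and zinc in acetic acid restores the arene to give A1.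
- Merits: the closure is a mild C–O bond formation whose site is fixed by the halogens, and its precedent in isodityrosine-type macrocycles is at least as good as that of the acylative closure of step 9.
- Weak points: four halogens must be installed and three removed (two are aryl chlorides), thallium is used stoichiometrically, and the ring must close around a flat tricycle whose arms diverge. The 1,3,7-substituted dibenzofuran of A2 still has to be made, so the ring A problem is moved, not solved.
- Against its better closure precedent, the chosen plan sets freedom from halogen handling, closure of the macrocycle before ring A is planar, and an actual construction of ring A.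

**Alternative 2:** The cuts are C3–C4 and C4a–C9b of ring A, in an intermediate that still lacks the C9a–C9b bond. Heating the cyclobutenone ethynyl ether A4 at high dilution would trigger four-electron ring opening, [2+2] addition to the alkyne, a second ring opening and six-electron closure. This gives A3, a 19-membered bis(diaryl ether) macrocycle with ring A complete.
- Merits: two C–C bonds, ring A and the macrocycle form in one reagent-free step, and the resorcinol pattern follows from the mechanism. In bonds per step this road is better than the chosen one.
- Weak points: the benzannulation is established between separate partners with the alkyne in excess, not as a macrocyclisation, and aryl ethynyl ethers are laborious and thermally fragile. A3 must still be converted to 23 by a dehydrogenative biaryl closure (Pd(OAc)2) that has to choose among four ortho/ortho' pairings and contract the ring from 19 to 18 atoms beside a free phenol.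
- The chosen plan pays more steps but has the C9a–C9b bond in the benzofuran from the start, and uses only known reaction classes.

**Alternative 3:** The cut is the bond between the bridge carbonyl carbon and C1 of ring C. In the 18-membered macrolactone A6, the dibenzofuran-7-ylacetic acid acylates the ring C phenol oxygen. CF3SO3H at low temperature would move the acyl group to the para carbon and give the carbocyclic bridge ketone A5.
- Merits: macrolactonisation is the most dependable ring closure discussed here, more so than step 9, and the ring C phenol needs no protecting group.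
- Weak points: once the ester C–O bond ionises in superacid the tether is lost, so the step is in effect a Friedel–Crafts macrocyclisation. It faces ortho/para competition, attack on the very electron-rich C2 and C4 of the 3-methoxydibenzofuran, and possible decarbonylation of the arylacetyl unit. The bridge carbonyl of A5 must then be reduced to CH2 before demethylation to 24, and the dibenzofuran is again presupposed.
- The chosen plan aims its one acylation at the most nucleophilic carbon present, and the carbonyl it makes is consumed as C1 of ring A.

Key step: step 13

Assumption: asterelin A has no stereogenic centre and is treated as conformationally mobile, so no SMILES carries a stereodescriptor; alkene 12 is used as an E/Z mixture and adduct 20 is a transient diastereomer mixture.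

Naming remark: in 15–19 "the macrocycle" is the 18-membered ring in which benzofuran C3 carries C(=O)CH2CH2 bound to C1 of ring D (1,4-phenylene), C4 of ring D is bound through oxygen to C3 of ring C (OMe on C4), and C1 of ring C is bound through CH2CH2 to benzofuran C6. In 20–24 dibenzofuran numbering is used: C1 carries the CH2CH2 link to ring D and C7 the CH2CH2 link to ring C.

## Route

Step 1
Reactants: 1 3-(4-hydroxyphenyl)propanoic acid
Product: 2 benzyl 3-(4-hydroxyphenyl)propanoate
Conditions: BnBr, KHCO3, DMF, 40 °C
Reagents that add atoms: benzyl bromide, BrCc1ccccc1
Why: Carboxylate O-alkylation (SN2); hydrogencarbonate ionises the acid but not the phenol, so only the ester forms. The benzyl ester is chosen because step 8 removes it in the hydrogenation that is needed anyway.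

Step 2
Reactants: 2 benzyl 3-(4-hydroxyphenyl)propanoate; 3 3-bromo-4-methoxybenzaldehyde
Product: 4 benzyl 3-[4-(5-formyl-2-methoxyphenoxy)phenyl]propanoate
Conditions: CuI (10 mol %), N,N-dimethylglycine hydrochloride (30 mol %), Cs2CO3, 1,4-dioxane, 90 °C
Reagents that add atoms: none
Why: Ligand-accelerated Ullmann diaryl ether synthesis, routine for aryl bromides with para-alkylphenols; the aldehyde and the ester tolerate anhydrous carbonate.

Step 3
Reactants: 4 benzyl 3-[4-(5-formyl-2-methoxyphenoxy)phenyl]propanoate
Product: 5 benzyl 3-{4-[5-(hydroxymethyl)-2-methoxyphenoxy]phenyl}propanoate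
Conditions: NaBH4, THF–H2O (9:1), 0 °C
Reagents that add atoms: none
Why: Chemoselective borohydride reduction of the aldehyde; the ester is inert at 0 °C and the alcohol-free medium excludes ester exchange.

Step 4
Reactants: 5 benzyl 3-{4-[5-(hydroxymethyl)-2-methoxyphenoxy]phenyl}propanoate
Product: 6 {3-[4-(3-benzyloxy-3-oxopropyl)phenoxy]-4-methoxybenzyl}triphenylphosphonium bromide
Conditions: PPh3·HBr, MeCN, reflux
Reagents that add atoms: triphenylphosphine hydrobromide, [Br-].c1ccc(cc1)[PH+](c1ccccc1)c1ccccc1
Why: Direct conversion of a benzylic alcohol to its phosphonium salt; the para-methoxy group lets the alcohol ionise under the mild acid and the phosphine captures the cation, so no separate bromide is needed.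

Step 5
Reactants: 7 3-hydroxy-4-iodobenzaldehyde; 8 but-3-yn-1-ol
Product: 10 2-(2-hydroxyethyl)-1-benzofuran-6-carbaldehyde, via alkynylphenol 9 (not isolated)
Conditions: PdCl2(PPh3)2 (3 mol %), CuI (5 mol %), Et3N, DMF, 25 → 70 °C
Reagents that add atoms: none
Why: Sonogashira coupling followed in the same pot by 5-endo-dig addition of the phenol to the alkyne, the standard benzofuran annulation of o-iodophenols. The para-formyl group speeds oxidative addition to zerovalent palladium and polarises the alkyne for attack at the distal carbon.

Step 6
Reactants: 10 2-(2-hydroxyethyl)-1-benzofuran-6-carbaldehyde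
Product: 11 2-(6-formyl-1-benzofuran-2-yl)ethyl acetate
Conditions: Ac2O, pyridine, DMAP (cat.), CH2Cl2, 0 °C → rt
Reagents that add atoms: acetic anhydride, CC(=O)OC(C)=O
Why: Acylation of the primary alcohol. The acetate withstands the ylide, hydrogenation and SnCl4, and keeps the alcohol from being esterified by the acid chloride of step 9.

Step 7
Reactants: 6 {3-[4-(3-benzyloxy-3-oxopropyl)phenoxy]-4-methoxybenzyl}triphenylphosphonium bromide; 11 2-(6-formyl-1-benzofuran-2-yl)ethyl acetate
Product: 12 benzyl 3-{4-[5-(2-{2-[2-(acetyloxy)ethyl]-1-benzofuran-6-yl}ethenyl)-2-methoxyphenoxy]phenyl}propanoate (E/Z mixture)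
Conditions: K2CO3, 18-crown-6 (cat.), CH2Cl2, reflux
Reagents that add atoms: none
Why: Wittig olefination of an aromatic aldehyde with a semistabilised benzyl ylide under solid–liquid phase transfer; the weak base spares both esters, and alkene geometry is irrelevant because step 8 saturates it.

Step 8
Reactants: 12 benzyl 3-{4-[5-(2-{2-[2-(acetyloxy)ethyl]-1-benzofuran-6-yl}ethenyl)-2-methoxyphenoxy]phenyl}propanoate
Product: 13 3-{4-[5-(2-{2-[2-(acetyloxy)ethyl]-1-benzofuran-6-yl}ethyl)-2-methoxyphenoxy]phenyl}propanoic acid
Conditions: H2 (1 atm), 10% Pd/C, EtOAc, rt
Reagents that add atoms: none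
Why: Catalytic hydrogenation saturates the stilbene and hydrogenolyses the benzyl ester in one operation; the benzofuran and the homobenzylic acetate are not reduced at atmospheric pressure.

Step 9
Reactants: 13 3-{4-[5-(2-{2-[2-(acetyloxy)ethyl]-1-benzofuran-6-yl}ethyl)-2-methoxyphenoxy]phenyl}propanoic acid
Product: 15 macrocyclic 3-acylbenzofuran carrying 2-(2-acetoxyethyl) on benzofuran C2, via acid chloride 14 (not isolated)
Conditions: (COCl)2, DMF (cat.), CH2Cl2, 0 °C → rt; evaporate; slow addition to SnCl4 (3 equiv), CH2Cl2, −20 → 0 °C, final concentration about 1 mM
Reagents that add atoms: oxalyl chloride, O=C(Cl)C(Cl)=O (supplies only the chlorine of intermediate 14; nothing from it remains in 15)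
Why: Intramolecular Friedel–Crafts acylation at C3 of a 2-alkylbenzofuran, the normal site of acylation of this heterocycle, run at high dilution as in macrocyclising acylations of thiophenes and arenes. The competing sites are much less nucleophilic: indanone closure on ring D would occur meta to its ether oxygen, and ring C can be reached only intermolecularly or through strained rings.

Step 10
Reactants: 15 macrocyclic 3-acylbenzofuran carrying 2-(2-acetoxyethyl) on benzofuran C2
Product: 16 macrocyclic 3-acylbenzofuran carrying 2-(2-hydroxyethyl) on benzofuran C2
Conditions: K2CO3 (0.2 equiv), MeOH–THF, 0 °C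
Reagents that add atoms: none
Why: Base-catalysed transesterification of a primary acetate; the low temperature and catalytic base keep E1cB loss of acetate from the CH2 on benzofuran C2 out of reach.

Step 11
Reactants: 16 macrocyclic 3-acylbenzofuran carrying 2-(2-hydroxyethyl) on benzofuran C2
Product: 17 macrocyclic 3-acylbenzofuran carrying 2-(carboxymethyl) on benzofuran C2
Conditions: TEMPO (7 mol %), NaClO2 (2 equiv), NaOCl (2 mol %), MeCN–phosphate buffer (pH 6.7), 35 °C
Reagents that add atoms: sodium chlorite, [Na+].[O-]Cl=O
Why: TEMPO/chlorite oxidation of a 2-arylethanol to the arylacetic acid, a protocol established on electron-rich arylethanols. The aldehyde is consumed as it forms at near-neutral pH, so it cannot condense with the neighbouring ketone, and hypochlorite is only catalytic.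

Step 12
Reactants: 17 macrocyclic 3-acylbenzofuran carrying 2-(carboxymethyl) on benzofuran C2
Product: 19 macrocyclic 3-acylbenzofuran carrying 2-(4-methoxy-2,4-dioxobutyl) on benzofuran C2, via acyl imidazolide 18 (not isolated)
Conditions: CDI, THF, rt; then Mg(O2CCH2CO2Me)2, THF, rt → 40 °C; cold 1 M HCl work-up
Reagents that add atoms: magnesium bis(methyl malonate), [Mg+2].COC(=O)CC([O-])=O.COC(=O)CC([O-])=O; 1,1'-carbonyldiimidazole, O=C(n1ccnc1)n1ccnc1 (supplies only the imidazolyl group of intermediate 18)
Why: Masamune–Brooks homologation: the magnesium malonate half-ester is C-acylated by the imidazolide and loses CO2, giving the β-keto ester under near-neutral conditions. The magnesium chelate of the product is a poor nucleophile, and any 21 formed prematurely is simply carried forward.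

Step 13
Reactants: 19 macrocyclic 3-acylbenzofuran carrying 2-(4-methoxy-2,4-dioxobutyl) on benzofuran C2
Product: 21 methyl 3-hydroxydibenzofuran-2-carboxylate bridged from C1 and C7 as in asterelin A with OMe on ring C (asterelin A ring C methyl ether 2-carboxylic acid methyl ester), via aldol adduct 20 (not isolated)
Conditions: Cs2CO3 (2 equiv), MeOH, rt → 50 °C; then 1 M HCl, 0 °C
Reagents that add atoms: none
Why: Carbonate removes a proton from the CH2 flanked by the chain ketone and the ester of 19, and this enolate carbon (future C2) adds to the acyl carbonyl on benzofuran C3 (future C1) to give adduct 20. E1cB loss of water across C1–C2 and enolisation of the remaining ketone through C4–H then give the aromatic 3-hydroxy ester 21; the closest known reaction type is the base-mediated aldol condensation–aromatisation that folds β,δ-diketo esters into resorcylates. Ring A closes in a 6-(enolexo)-exo-trig mode. No stereocentre results, because the two centres of 20 disappear on dehydration. The selectivity required is regiochemical: the reverse aldol sense (the CH2 alpha to the C1 ketone onto the chain ketone) is suppressed because that CH2 is far less acidic and the chain ketone is held as the non-electrophilic keto ester enolate, while the third acidic CH2 (future C4) could only close a four-membered ring. The furan oxygen stands in for the third carbonyl of a triketide, so only this one fold exists, and O-cyclisation to a hemiketal is reversible. Aromatisation is irreversible and pays for drawing the bridge carbon into the dibenzofuran plane inside the 18-membered ring; methanol as solvent makes ester exchange degenerate.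

Step 14
Reactants: 21 asterelin A ring C methyl ether 2-carboxylic acid methyl ester
Product: 23 asterelin A ring C methyl ether, via resorcylic acid 22 (not isolated)
Conditions: KOH, DMSO–H2O (4:1), 90 °C; aq. HCl to pH 2; crude acid in DMSO, 130 °C
Reagents that add atoms: potassium hydroxide, [K+].[OH-] (supplies one carboxyl oxygen of intermediate 22; nothing from it remains in 23)
Why: Saponification of a hindered salicylate-type ester, then thermal protodecarboxylation. The carboxyl of 22 sits ortho to OH and para to the furan oxygen, so ipso protonation is easy, as in orsellinic-type acids.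

Step 15
Reactants: 23 asterelin A ring C methyl ether
Product: 24 asterelin A
Conditions: BBr3 (4 equiv), CH2Cl2, −78 → 0 °C; then H2O
Reagents that add atoms: none
Why: Lewis acid-mediated cleavage of an aryl methyl ether by bromide attack at the methyl carbon; aryl–O–aryl bonds of the diaryl ether and the dibenzofuran offer no such carbon and are inert.

## Compound list

1 | 3-(4-hydroxyphenyl)propanoic acid | OC(=O)CCc1ccc(O)cc1 | starting material
2 | benzyl 3-(4-hydroxyphenyl)propanoate | O=C(CCc1ccc(O)cc1)OCc1ccccc1 | intermediate
3 | 3-bromo-4-methoxybenzaldehyde | COc1ccc(C=O)cc1Br | starting material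
4 | benzyl 3-[4-(5-formyl-2-methoxyphenoxy)phenyl]propanoate | COc1ccc(C=O)cc1Oc1ccc(CCC(=O)OCc2ccccc2)cc1 | intermediate
5 | benzyl 3-{4-[5-(hydroxymethyl)-2-methoxyphenoxy]phenyl}propanoate | COc1ccc(CO)cc1Oc1ccc(CCC(=O)OCc2ccccc2)cc1 | intermediate
6 | {3-[4-(3-benzyloxy-3-oxopropyl)phenoxy]-4-methoxybenzyl}triphenylphosphonium bromide | [Br-].COc1ccc(C[P+](c2ccccc2)(c2ccccc2)c2ccccc2)cc1Oc1ccc(CCC(=O)OCc2ccccc2)cc1 | intermediate
7 | 3-hydroxy-4-iodobenzaldehyde | O=Cc1ccc(I)c(O)c1 | starting material
8 | but-3-yn-1-ol | C#CCCO | starting material
9 | 3-hydroxy-4-(4-hydroxybut-1-yn-1-yl)benzaldehyde | O=Cc1ccc(C#CCCO)c(O)c1 | intermediate (not isolated)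
10 | 2-(2-hydroxyethyl)-1-benzofuran-6-carbaldehyde | O=Cc1ccc2cc(CCO)oc2c1 | intermediate
11 | 2-(6-formyl-1-benzofuran-2-yl)ethyl acetate | CC(=O)OCCc1cc2ccc(C=O)cc2o1 | intermediate
12 | benzyl 3-{4-[5-(2-{2-[2-(acetyloxy)ethyl]-1-benzofuran-6-yl}ethenyl)-2-methoxyphenoxy]phenyl}propanoate, E/Z mixture | CC(=O)OCCc1cc2ccc(C=Cc3ccc(OC)c(Oc4ccc(CCC(=O)OCc5ccccc5)cc4)c3)cc2o1 | intermediate
13 | 3-{4-[5-(2-{2-[2-(acetyloxy)ethyl]-1-benzofuran-6-yl}ethyl)-2-methoxyphenoxy]phenyl}propanoic acid | CC(=O)OCCc1cc2ccc(CCc3ccc(OC)c(Oc4ccc(CCC(=O)O)cc4)c3)cc2o1 | intermediate
14 | 3-{4-[5-(2-{2-[2-(acetyloxy)ethyl]-1-benzofuran-6-yl}ethyl)-2-methoxyphenoxy]phenyl}propanoyl chloride | CC(=O)OCCc1cc2ccc(CCc3ccc(OC)c(Oc4ccc(CCC(=O)Cl)cc4)c3)cc2o1 | intermediate (not isolated)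
15 | macrocyclic 3-acylbenzofuran, 2-(2-acetoxyethyl) on benzofuran C2 | CC(=O)OCCc1oc2cc3ccc2c1C(=O)CCc1ccc(cc1)Oc1cc(CC3)ccc1OC | intermediate
16 | macrocyclic 3-acylbenzofuran, 2-(2-hydroxyethyl) on benzofuran C2 | OCCc1oc2cc3ccc2c1C(=O)CCc1ccc(cc1)Oc1cc(CC3)ccc1OC | intermediate
17 | macrocyclic 3-acylbenzofuran, 2-(carboxymethyl) on benzofuran C2 | OC(=O)Cc1oc2cc3ccc2c1C(=O)CCc1ccc(cc1)Oc1cc(CC3)ccc1OC | intermediate
18 | macrocyclic 3-acylbenzofuran, 2-[2-(imidazol-1-yl)-2-oxoethyl] on benzofuran C2 | O=C(Cc1oc2cc3ccc2c1C(=O)CCc1ccc(cc1)Oc1cc(CC3)ccc1OC)n1ccnc1 | intermediate (not isolated)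
19 | macrocyclic 3-acylbenzofuran, 2-(4-methoxy-2,4-dioxobutyl) on benzofuran C2 | COC(=O)CC(=O)Cc1oc2cc3ccc2c1C(=O)CCc1ccc(cc1)Oc1cc(CC3)ccc1OC | intermediate
20 | methyl 1-hydroxy-3-oxo-1,2,3,4-tetrahydrodibenzofuran-2-carboxylate bridged from C1 and C7 as in 21, diastereomer mixture | O=C1C(C(=O)OC)C2(O)c3c(C1)oc1cc(ccc13)CCc1ccc(OC)c(c1)Oc1ccc(cc1)CC2 | intermediate (not isolated)
21 | asterelin A ring C methyl ether 2-carboxylic acid methyl ester | Oc1c(C(=O)OC)c2c3c(c1)oc1cc(ccc13)CCc1ccc(OC)c(c1)Oc1ccc(cc1)CC2 | intermediate
22 | asterelin A ring C methyl ether 2-carboxylic acid | Oc1c(C(=O)O)c2c3c(c1)oc1cc(ccc13)CCc1ccc(OC)c(c1)Oc1ccc(cc1)CC2 | intermediate (not isolated)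
23 | asterelin A ring C methyl ether | Oc1cc2c3c(c1)oc1cc(ccc13)CCc1ccc(OC)c(c1)Oc1ccc(cc1)CC2 | intermediate
24 | asterelin A | Oc1cc2c3c(c1)oc1cc(ccc13)CCc1ccc(O)c(c1)Oc1ccc(cc1)CC2 | target

## Step count and risks

Total: 15 steps. Longest linear sequence: 13 steps (1–4, then 7–15).

**Step 13 (key step).** Addition may be slow or reversible, because the acyl carbonyl is conjugated with the furan oxygen and must twist out of the benzofuran plane inside the macrocycle. On long exposure to base, closure in the reverse sense or retro-Claisen methanolysis of the keto ester could then take over. The fallback sets out from acid 17 and comes back at 23.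
- Acid 17 is esterified (TMSCHN2) to the methyl ester F1.
- The Reformatsky reagent BrZnCH2CO2Me in THF, a weakly basic nucleophile, adds to the ketone, making the C1–C2 bond intermolecularly and giving the hydroxy diester F2.
- NaOMe in MeOH closes ring A by Dieckmann condensation of the arylacetate carbon onto the new ester, and acid-catalysed loss of water gives the 3-hydroxy 4-carboxylate F3. Closure in the other Dieckmann sense would give 21 itself.
- Saponification to the acid F4 and decarboxylation under the conditions of step 14 give 23.

Here the ketone is consumed by an external nucleophile before any ring closure, so neither its low electrophilicity nor enolisation of the bridge CH2 matters.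

**Step 9.** Oligomerisation, or cyclisation of the acylating carbon onto its own ring D, may outrun closure of the 18-membered ring, and the acetate may tie up the Lewis acid. The fallback acylates intermolecularly and closes the ring by the Wittig reaction; it sets out from 6 and 11 and comes back at 15.
- Hydrogenolysis (H2, Pd/C) of the benzyl ester of 6 gives the phosphonium acid F5, converted with (COCl)2 to the acid chloride F6.
- F6 acylates 11 at benzofuran C3 (SnCl4, CH2Cl2, ordinary concentration) to give the keto aldehyde phosphonium salt F7.
- K2CO3/18-crown-6 at high dilution closes the ring to the macrocyclic stilbene F8 (E/Z mixture), and hydrogenation (H2, Pd/C) gives 15.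

**Step 12.** The activated acid has a very acidic CH2 next to a ketone-bearing benzofuran. Ketene formation with self-condensation, enol lactonisation onto the ketone, or decarboxylation of 17 (a vinylogous β-keto acid) on handling may erode the acylation. The fallback avoids the acid altogether; it sets out from 16 and comes back at 19. Dess–Martin oxidation of 16 gives the aldehyde F9, and Roskamp homologation (methyl diazoacetate, SnCl2 cat., CH2Cl2) converts it directly to 19. This also removes the dependence on step 11.

**Step 14.** Hydrolysis may stall, because the ester is flanked by two ortho substituents and hydrogen-bonded to the phenol, and forcing base may degrade the material before decarboxylation is complete. The fallback reverses the order of the last two operations; it sets out from 21 and comes back at 24. Excess BBr3 (CH2Cl2, −78 °C → rt) cleaves both O–methyl bonds by attack at carbon, giving the dihydroxy acid F10, which is decarboxylated by heating in DMSO to give 24.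

## Further compounds

F1 | step 13 | macrocyclic 3-acylbenzofuran with 2-(2-methoxy-2-oxoethyl) on benzofuran C2 (methyl ester of 17) | COC(=O)Cc1oc2cc3ccc2c1C(=O)CCc1ccc(cc1)Oc1cc(CC3)ccc1OC
F2 | step 13 | hydroxy diester from Reformatsky addition to F1, racemic tertiary alcohol | COC(=O)Cc1oc2cc3ccc2c1C(O)(CC(=O)OC)CCc1ccc(cc1)Oc1cc(CC3)ccc1OC
F3 | step 13 | asterelin A ring C methyl ether 4-carboxylic acid methyl ester | COC(=O)c1c(O)cc2c3c1oc1cc(ccc13)CCc1ccc(OC)c(c1)Oc1ccc(cc1)CC2
F4 | step 13 | asterelin A ring C methyl ether 4-carboxylic acid | OC(=O)c1c(O)cc2c3c1oc1cc(ccc13)CCc1ccc(OC)c(c1)Oc1ccc(cc1)CC2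
F5 | step 9 | {3-[4-(2-carboxyethyl)phenoxy]-4-methoxybenzyl}triphenylphosphonium bromide | [Br-].COc1ccc(C[P+](c2ccccc2)(c2ccccc2)c2ccccc2)cc1Oc1ccc(CCC(=O)O)cc1
F6 | step 9 | {3-[4-(3-chloro-3-oxopropyl)phenoxy]-4-methoxybenzyl}triphenylphosphonium bromide | [Br-].COc1ccc(C[P+](c2ccccc2)(c2ccccc2)c2ccccc2)cc1Oc1ccc(CCC(=O)Cl)cc1
F7 | step 9 | open-chain 3-acylbenzofuran with 6-formyl, 2-(2-acetoxyethyl) and the ring C benzylphosphonium bromide | [Br-].CC(=O)OCCc1oc2cc(C=O)ccc2c1C(=O)CCc1ccc(Oc2cc(C[P+](c3ccccc3)(c3ccccc3)c3ccccc3)ccc2OC)cc1
F8 | step 9 | macrocyclic stilbene analogue of 15 (CH=CH between ring C and benzofuran C6), E/Z mixture | CC(=O)OCCc1oc2cc3ccc2c1C(=O)CCc1ccc(cc1)Oc1cc(C=C3)ccc1OC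
F9 | step 12 | macrocyclic 3-acylbenzofuran with 2-(2-oxoethyl) on benzofuran C2 | O=CCc1oc2cc3ccc2c1C(=O)CCc1ccc(cc1)Oc1cc(CC3)ccc1OC
F10 | step 14 | asterelin A 2-carboxylic acid | Oc1c(C(=O)O)c2c3c(c1)oc1cc(ccc13)CCc1ccc(O)c(c1)Oc1ccc(cc1)CC2
A1 | alternative 1 | bromo dichloro asterelin A 3-methyl ether | COc1cc2c3c(c1)oc1cc(ccc13)CCc1cc(Br)c(O)c(c1)Oc1c(Cl)cc(cc1Cl)CC2
A2 | alternative 1 | 7-[2-(3,5-dibromo-4-hydroxyphenyl)ethyl]-1-[2-(3,5-dichloro-4-hydroxyphenyl)ethyl]-3-methoxydibenzofuran | COc1cc(CCc2cc(Cl)c(O)c(Cl)c2)c2c(c1)oc1cc(CCc3cc(Br)c(O)c(Br)c3)ccc12
A3 | alternative 2 | 19-membered bis(diaryl ether) macrocycle with ring A in place | Oc1cc2cc(c1)Oc1cccc(c1)CCc1ccc(OC)c(c1)Oc1ccc(cc1)CC2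
A4 | alternative 2 | open-chain 3-substituted cyclobut-2-enone carrying the aryl ethynyl ether | C#COc1cccc(CCc2ccc(OC)c(Oc3ccc(CCC4=CC(=O)C4)cc3)c2)c1
A5 | alternative 3 | bridge ketone of asterelin A 3-methyl ether | COc1cc2c3c(c1)oc1cc(ccc13)CC(=O)c1ccc(O)c(c1)Oc1ccc(cc1)CC2
A6 | alternative 3 | 18-membered phenolic macrolactone | COc1cc2c3c(c1)oc1cc(ccc13)CC(=O)Oc1ccccc1Oc1ccc(cc1)CC2
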